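The numbers in the tables are simulated from invented constants; noise was put on by code.

Take a ratio. You asked for a quick number on this flask, and here is what we have:

| flask | substrate | partner | remark | time |
|---|---|---|---|---|
| west | 1.2 M | 0.996 M | run made earlier |  |
| flask | 0.83 M | 0.996 M |  | 6.0 d |

west run (percent of the substrate charged)

| time / h | open intermediate / % | target / % | substrate / % |
|---|---|---|---|
| 2.50 | 30.4 | 11.9 | 43.7 |
| 5.00 | 20.4 | 29.4 | 22.4 |
| 12.0 | 6.5 | 50.7 | 4.5 |
| 30.0 | 0.9 | 54.1 | 0.3 |

(standard deviation of a reading: 0.3 percentage points)

* time up to 6.0 d at which open intermediate stands highest
* the amount of open intermediate, in percent of the substrate charged, at that time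
* earliest time at which at least nineteen twentieths of that best amount are there, in d
* latest time at which they still are, in d



Open intermediate stands highest at the moment when substrate feeds it as fast as it is used up, so I compare those two rates. Over the first 2.50 h of the west run, substrate fell with a mean first-order constant of

k(make) = 0.331 h⁻¹

Between 2.50 h and 5.00 h, what substrate lost plus what open intermediate lost, over the mean open intermediate and the time, gives

k(use) = 0.493 h⁻¹

Both are readings. Their quotient, ρ = 0.672, is the crossing ratio, the [open intermediate]/[substrate] at which making equals use.

I treat these as consecutive first-order steps and carry both constants to this flask, which has the same partner charge and less substrate. That is my own reckoning: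

time = ln(k(use)/k(make))/(k(use) − k(make)) = 0.102 d

height = ρ^(1/(1 − ρ)) = 29.8%

Your forecast gives 0.104 d and 32%, with a window from 0.073 d to 0.148 d, and says “The peak comes early”. My time is close to yours, but my height is lower.

This flask peaks at 0.0846 d with 33.1%, and the window runs from 0.0607 d to 0.116 d. The peak came sooner than your time or mine. At 0.0999 d, past the peak, open intermediate is made at 0.852 of the rate at which it is used, each step taken net. At the best time this flask holds 33.1% open intermediate and 50.4% substrate, a quotient of 0.657 beside the crossing ratio of 0.672 read from the west run.

    partner → second intermediate (k = 0.289 h⁻¹)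
    2 open intermediate → homo product (k = 0.343 M⁻¹ h⁻¹)
    target ⇌ isomer of the product (K = 18.0, k = 0.00558 h⁻¹)
    substrate ⇌ open intermediate (K = 2.90, k = 0.386 h⁻¹)
    open intermediate + second intermediate → target (k = 0.725 M⁻¹ h⁻¹)

Now take the neighbour flask with 0.60 M of partner and the substrate charge of this flask. If I scale k(use) with the partner charge, which is my assumption, the crossing ratio becomes 1.12 and the height 38.9%. The computed best there is 35.9%.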